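- Of the constants I need one, the selectivity factor S: the rate constant for capture of the intermediate by the second nucleophile over that for capture by the first.

the same everywhere: starting material 15 mM

| run | first nucleophile | second nucleophile | protic impurity | remark | time |
|---|---|---|---|---|---|
| birch | 1 equiv | 0.95 equiv | 0.75 mM | run made earlier |  |
| larch | 1.5 equiv | 0.95 equiv | 0.75 mM | run made earlier |  |
| elm | 2 equiv | 0.47 equiv | 0.75 mM | run made earlier |  |
| flask | 2.00 equiv | 0.950 equiv | 0.750 mM |  | 3.0 h |

| run | time / h | other capture product / % | target / % |
|---|---|---|---|
| birch | 0.500 | 86 | 3 |
| birch | 1.00 | 90 | 10 |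
| birch | 1.33 | 85 | 10 |
| birch | 2.00 | 91 | 8 |
| birch | 2.50 | 86 | 12 |
| larch | 0.200 | 70 | 4 |
| larch | 0.667 | 87 | 8 |
| larch | 1.00 | 86 | 13 |
| larch | 1.50 | 86 | 13 |
| larch | 2.50 | 86 | 13 |
| elm | 0.200 | 41 | 14 |
| elm | 0.667 | 43 | 38 |
| elm | 1.00 | 42 | 41 |
| elm | 1.50 | 38 | 43 |
| elm | 2.50 | 42 | 51 |

(each reading ± 2 percentage points)

* ratio of other capture product to target at 20 s
* ratio of other capture product to target at 8.0 min
* ratio of other capture product to target at 3.0 h
* which of other capture product and target there is more of at 3.0 h

- steps under discussion: starting material <-> intermediate; first nucleophile + intermediate -> target; second nucleophile + intermediate -> other capture product; intermediate -> decomposed reagent; second nucleophile + protic impurity -> quenched reagent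

- The protic impurity takes its share of the second nucleophile, so the usable charge in larch is 90.0 % of the starting material. Elm levels near 42 % against its usable 42.0 %, but larch stops at 86 %, and I read that gap as second nucleophile left over.
- The first nucleophile is nearly constant: in the flask, a target near larch's 13 % costs about 6.50 % of its charge. I freeze it at its mean, and the rate ratio S[second nucleophile]/[first nucleophile] integrates to target = ([first nucleophile]/S) ln(usable charge/[second nucleophile] left), in fractions of the starting material.
- Larch gives 55.7 at 0.200 h and 34.4 at 2.50 h. These disagree, with a scatter of 2 percentage points on a reading of 4 % and on a leftover near 4.00 %, so I carry their mean as my reading of the selectivity factor, S = 45.0.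
- At 20 s the ratio should be S times second over first nucleophile as charged, 21.4.
- For 8.0 min in the flask I need a clock, and I borrow larch's first-order approach to its plateau, which gives an estimate of 58.0 % other capture product. With the first nucleophile frozen at 1.94 equiv, the rule gives target 4.44 %, so the ratio is 13.1.
- For 3.0 h, larch's leftover gives target 13.4 %. But larch's products sum to 99.0 %, and taking that sum for the flask puts the leftover at 4.40 %, which gives 13.0 %. I take their mean 13.2 %, so I expect the other capture product to lead in the flask at a ratio of 6.51.
- The forecast gives 20, 11 and 8, with other capture product ahead, holding that “the second nucleophile captures the intermediate far better than the first”; its end ratio stands above mine.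
- The flask gives 21.9, 12.9 and 6.82, with other capture product ahead at 86.2 % against 12.6 %.

    starting material ⇌ intermediate (K = 0.00240, k = 0.00390 s⁻¹)
    first nucleophile + intermediate → target (k = 7.00 M⁻¹ s⁻¹)
    second nucleophile + intermediate → other capture product (k = 340 M⁻¹ s⁻¹)
    intermediate → decomposed reagent (k = 0.0180 s⁻¹)
    second nucleophile + protic impurity → quenched reagent (k = 5.10 M⁻¹ s⁻¹)

- In the flask, capture by the second nucleophile reaches the midpoint of its turnover at 0.0645 h, earlier than capture by the first at 0.190 h, while starting material feeds the intermediate, with 96 % of that step's turnover done by 0.600 h. At 3.00 h starting material stands at 0 % and second nucleophile at 4.0 % of its charge, and S with that leftover reckons the target at 13.6 %, against 12.6 % in the flask. For the neighbour flask with 0.240 equiv of second nucleophile, S times the charges gives 5.40 at 20 s, where that neighbour flask stands at 5.29.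

The runs come from a simulation with made-up constants; scatter was added.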